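I decide to treat each slow addition as a delay, and to ask what that delay costs in D at the end of the run.

| flask | J | Z | remark | time |
|---|---|---|---|---|
| Thursday's | 20 mM | 2 equiv | run made earlier |  |
| Sunday's | 10 mM | 2 equiv | run made earlier |  |
| Wednesday's | 15 mM | 2 equiv | run made earlier |  |
| north-east | 20 mM (fed, over 15 min) | 2.00 equiv | all else is in the flask from the start; the feed brings no volume worth counting | 80 min |
| west | 20 mM | 2.00 equiv (fed, over 1.5 min) | all else is in the flask from the start; the feed brings no volume worth counting | 80 min |
| south-west | 20 mM | 2.00 equiv (fed, over 15 min) | all else is in the flask from the start; the feed brings no volume worth counting | 80 min |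
| north-west | 20 mM | 2.00 equiv | everything together at the start | 80 min |
| south | 20 mM (in portions, 3, over 15 min) | 2.00 equiv | first portion at the start, last at 15 min | 80 min |

| run | time / min | D / % | J / % |
|---|---|---|---|
| Thursday's | 10.0 | 0.1 | 89.6 |
| Thursday's | 30.0 | 2.1 | 71.9 |
| Thursday's | 50.0 | 7.1 | 58.6 |
| Thursday's | 80.0 | 12.7 | 42.6 |
| Sunday's | 20.0 | 0.7 | 80.8 |
| Sunday's | 40.0 | 2.3 | 65.0 |
| Sunday's | 60.0 | 5.3 | 52.6 |
| Sunday's | 80.0 | 7.8 | 43.2 |
| Wednesday's | 6.00 | 0.2 | 93.6 |
| Wednesday's | 15.0 | 0 | 84.9 |
| Wednesday's | 30.0 | 1.6 | 72.2 |
| Wednesday's | 80.0 | 10.5 | 42.9 |

(standard deviation of a reading: 0.3 percentage points)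

- what was read earlier has a scatter of 0.3 percentage points, one standard deviation

- the flask that comes out highest in amount of D, in percent of the J charged, or "all alike" when all lie within 1.5 percentage points (north-east / west / south-west / north-west / south / all alike)
- D at the end, in percent of the J charged, north-east
- D at the end, in percent of the J charged, west
- D at the end, in percent of the J charged, south-west
- D at the end, in percent of the J charged, north-west
- D at the end, in percent of the J charged, south

Thursday's run has the recipe of north-west, so I start north-west from its reading of 12.7% at 80.0 min. Over the last 30.0 min of Thursday's run, D rose by 5.6 percentage points. A steady feed over 15 min arrives 7.50 min late on average, and I take the same for the 3 equal portions of south, with the middle one falling midway. The rise per minute times that lateness gives 1.4 points; I call this the delay cost, the late rise of D per minute times the mean lateness of the addition.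

But a shift in time is honest only if J runs on its own clock. The J left at the end reads 42.6%, 43.2% and 42.9% at 20 mM, 10 mM and 15 mM, so J passes this test. D does not: it reads 7.8% at 10 mM against 12.7% at 20 mM, and a feed keeps J thin early. Yet Thursday's D reads 0.1% at 10.0 min, so the thin stretch falls inside the lag, the induction period.

A second doubt is that the curve bends, since the stretch before rose 5 points in 20.0 min, faster per minute than the last one. The delay lies at the flat end, so my cost is high if anything, and the scatter moves it by about 0.11 points.

So I commit to 11.3% for north-east and south. For the Z feeds I can say less, and I place south-west between that figure and 12.7%, with west near 12.7%. The spread is smaller than the margin of 1.5 points, but narrowly.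

The forecast gives north-east 11.3%, west 12.7%, south-west 12.5%, north-west 12.7% and south 11.3%, a firmer south-west than mine, and it ends “just inside 1.5, so I call it all alike”.

The flasks give north-east 11.5%, west 12.2%, south-west 11.9%, north-west 12.3% and south 11.5%: all alike.

    J ⇌ L (K = 14.0, k = 1.83 × 10⁻⁴ /s)
    Z → X (k = 3.87 × 10⁻⁴ /s)
    L + X → D (k = 0.00849 /M/s)
    D → G (k = 4.84 × 10⁻⁴ /s)

In north-west the half-life of D by the path to G alone, 24 min, is shorter than the 80 min of the run, and D ends beside 11.5% of G. The delay cost of 1.4 points stands against a gap of 0.80 points between north-west and north-east. North-east fed over 45.0 min is 22.5 min late on average, which scales the delay cost to 4.2 points, and that flask gives 9.37%, a gap of 2.9 points.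

All runs are simulated for substances that don't exist.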